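**Retrosynthetic overview**
1. Target ⇒ cyclohexanol with a free C1 hydroxyl + angelic acid (late esterification of the only free OH).
2. Cyclohexanol ⇒ acyclic C15 diacetoxy aldehyde: the single ring is closed by a C1–C6 cationic (Prins-type) cyclisation, the same alkene-onto-cation closure that gives the bisabolyl cation in the biosynthesis, and the C7 cation is quenched by internal hydride transfer, so C1, C6 and C7 arise together.
3. Aldehyde ⇒ acyclic triene diol (bis-acetylation; terminal vinyl → aldehyde).
4. Triene diol ⇒ E-homoallylic alcohol + crotyl donor (C3–C4 bond, anti C3/C4 pair).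
5. Homoallylic alcohol ⇒ 3-methylbut-2-enal + allenylboronate (C9 centre), a methyl from carboalumination, and oxirane. Ring order: one ring only, formed in the sixth of seven steps.

Assumption and convention: each chiral catalyst antipode named is the one expected to give the stated configuration (its mirror image is used if induction proves opposite); locants C1–C11 are those of the chain of aldehyde 12 and are kept for the same atoms after ring closure.

Step 1
Reactants: 1 3-methylbut-2-enal; 2 allenylboronic acid pinacol ester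
Product: 3 (4R)-6-methylhept-5-en-1-yn-4-ol
Conditions: (R)-3,3′-bis(2,4,6-triisopropylphenyl)-1,1′-binaphthyl-2,2′-diyl hydrogen phosphate ((R)-TRIP, 5 mol %), 4 Å MS, toluene, −20 °C
Reagents that add atoms: none
Why: Chiral phosphoric acid-catalysed asymmetric propargylboration (SE2′ through a six-membered chair with the acid bound to the boronate) adds the propargyl unit to the Re face of the enal and so sets the future C9 carbinol as R under catalyst control.

Step 2
Reactants: 3 (4R)-6-methylhept-5-en-1-yn-4-ol; 4 oxirane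
Product: 7 (3E,6R)-4,8-dimethylnona-3,7-diene-1,6-diol, via E-vinylalane 5 (not isolated), via lithium alanate 6 (not isolated)
Conditions: Me3Al, Cp2ZrCl2 (cat.), CH2Cl2, 0 °C → rt; evaporate; n-BuLi, THF–hexane, −78 °C; 4, −78 → 0 °C; aq. HCl
Reagents that add atoms: trimethylaluminium, C[Al](C)C
Why: Negishi zirconium-catalysed syn-carboalumination of the terminal alkyne (tolerant of the free hydroxyl as its aluminium alkoxide) puts the methyl on the internal carbon with E geometry, and the derived alkenylalanate opens oxirane with retention of alkene geometry; the carbinol centre is untouched.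

Step 3
Reactants: 7 (3E,6R)-4,8-dimethylnona-3,7-diene-1,6-diol; 8 but-3-en-2-yl acetate
Product: 10 (3S,4R,6E,9R)-3,7,11-trimethyldodeca-1,6,10-triene-4,9-diol, via hydroxy aldehyde 9 (not isolated)
Conditions: [Ir(cod)Cl]2 (2.5 mol %), (S)-SEGPHOS (5 mol %), 4-cyano-3-nitrobenzoic acid (10 mol %), Cs2CO3 (20 mol %), THF, 90 °C
Reagents that add atoms: none
Why: Krische iridium-catalysed transfer-hydrogenative anti-crotylation from the alcohol oxidation level dehydrogenates only the primary alcohol to the transient β,γ-unsaturated aldehyde 9, which is trapped at once by the (E)-σ-crotyliridium species through a closed chair (Si-face attack), setting C3 (S) and C4 (R) anti under catalyst control.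

Step 4
Reactants: 10 (3S,4R,6E,9R)-3,7,11-trimethyldodeca-1,6,10-triene-4,9-diol
Product: 11 (3S,4R,6E,9R)-3,7,11-trimethyldodeca-1,6,10-triene-4,9-diyl diacetate
Conditions: Ac2O, pyridine, 4-(dimethylamino)pyridine (cat.), CH2Cl2, 0 °C → rt
Reagents that add atoms: acetic anhydride, CC(=O)OC(C)=O
Why: Nucleophile-catalysed acylation of both secondary alcohols installs the two acetates of the target in one operation and masks the C4 hydroxyl, which would otherwise form a lactol with the C1 aldehyde; no stereocentre is touched.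

Step 5
Reactants: 11 (3S,4R,6E,9R)-3,7,11-trimethyldodeca-1,6,10-triene-4,9-diyl diacetate
Product: 12 (3S,4R,6E,9R)-4,9-diacetoxy-3,7,11-trimethyldodeca-6,10-dienal
Conditions: PdCl2(PhCN)2 (12 mol %), CuCl2·2H2O (12 mol %), AgNO2 (6 mol %), O2 (1 atm), t-BuOH/MeNO2 (15:1), rt
Reagents that add atoms: dioxygen, O=O
Why: Nitrite-modified aldehyde-selective (anti-Markovnikov) Wacker oxidation converts only the monosubstituted alkene, the allylic methyl branch and the homoallylic acetate steering oxygen to the terminal carbon, while the trisubstituted alkenes are inert to divalent palladium here; no stereocentre is formed.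

Step 6
Reactants: 12 (3S,4R,6E,9R)-4,9-diacetoxy-3,7,11-trimethyldodeca-6,10-dienal
Product: 14 (1R,2S,4R,5S)-4-acetoxy-2-[(2R,4R)-4-acetoxy-6-methylhept-5-en-2-yl]-5-methylcyclohexan-1-ol, via silyl ether triflate 13 (not isolated)
Conditions: iPr2SiHCl, AgOTf, CH2Cl2, 0 °C; add to 12, CH2Cl2, −78 → −40 °C; pyridine, then HF·pyridine, THF, −78 → 0 °C
Reagents that add atoms: none
Why: Proposed new method: a silyl-triflate-triggered Prins cyclisation terminated by intramolecular hydride transfer, in which O-silylation of the aldehyde by iPr2SiH(OTf) gives a silyloxocarbenium ion that is attacked by the C6=C7 alkene through a chair (C3 methyl, C1–OSi and the C6 side chain equatorial, C4 acetate axial, favoured by about 1 kcal/mol over the alternative chair), forming the C1–C6 bond and a tertiary C7 cation that is quenched by a 1,5-hydride shift from the Si–H on the C1 oxygen through a six-membered chair (hydride to the C7 face syn to C1 and anti to C5, after a least-motion rotation of about 30° about C6–C7 that keeps the larger C8 chain eclipsing C6–H and places the C7 methyl between C1 and C5), so that C1 (R), C6 (S) and C7 (R) are set at once; the closest known reactions are Lewis-acid Prins and carbonyl-ene cyclisations of citronellal-type aldehydes, the Lewis-acid-triggered hydride delivery from β-(diisopropylsilyloxy) ketones through the same six-membered array, and ionic hydrogenation of tertiary carbocations by hydrosilanes.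

Step 7
Reactants: 14 (1R,2S,4R,5S)-4-acetoxy-2-[(2R,4R)-4-acetoxy-6-methylhept-5-en-2-yl]-5-methylcyclohexan-1-ol; 15 angelic acid
Product: 16 (1R,2S,4R,5S)-4-acetoxy-2-[(2R,4R)-4-acetoxy-6-methylhept-5-en-2-yl]-5-methylcyclohexyl (2Z)-2-methylbut-2-enoate
Conditions: 15, 2,4,6-trichlorobenzoyl chloride, Et3N, toluene, rt; then 14, toluene, 80 °C
Reagents that add atoms: none
Why: Yamaguchi esterification through the angelic 2,4,6-trichlorobenzoic mixed anhydride acylates the only free (equatorial, secondary) hydroxyl without a nucleophilic amine catalyst, which keeps Z→E isomerisation to the tiglate minimal; no stereocentre is touched.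

**Compound list**
1 | 3-methylbut-2-enal | CC(C)=CC=O | starting material
2 | allenylboronic acid pinacol ester (4,4,5,5-tetramethyl-2-(propa-1,2-dien-1-yl)-1,3,2-dioxaborolane) | C=C=CB1OC(C)(C)C(C)(C)O1 | starting material
3 | (4R)-6-methylhept-5-en-1-yn-4-ol | C#CC[C@@H](O)C=C(C)C | intermediate
4 | oxirane | C1CO1 | starting material
5 | dimethyl{(1E,4R)-4-[(dimethylalumanyl)oxy]-2,6-dimethylhepta-1,5-dien-1-yl}alumane (E-vinylalane) | C[Al](C)/C=C(\C)C[C@@H](O[Al](C)C)C=C(C)C | intermediate
6 | lithium butyl{(1E,4R)-4-[(dimethylalumanyl)oxy]-2,6-dimethylhepta-1,5-dien-1-yl}dimethylaluminate | [Li+].CCCC[Al-](C)(C)/C=C(\C)C[C@@H](O[Al](C)C)C=C(C)C | intermediate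
7 | (3E,6R)-4,8-dimethylnona-3,7-diene-1,6-diol | OCC/C=C(\C)C[C@@H](O)C=C(C)C | intermediate
8 | but-3-en-2-yl acetate (racemic) | CC(OC(C)=O)C=C | starting material
9 | (3E,6R)-6-hydroxy-4,8-dimethylnona-3,7-dienal | O=CC/C=C(\C)C[C@@H](O)C=C(C)C | intermediate
10 | (3S,4R,6E,9R)-3,7,11-trimethyldodeca-1,6,10-triene-4,9-diol | C=C[C@H](C)[C@H](O)C/C=C(\C)C[C@@H](O)C=C(C)C | intermediate
11 | (3S,4R,6E,9R)-3,7,11-trimethyldodeca-1,6,10-triene-4,9-diyl diacetate | C=C[C@H](C)[C@H](OC(C)=O)C/C=C(\C)C[C@@H](OC(C)=O)C=C(C)C | intermediate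
12 | (3S,4R,6E,9R)-4,9-diacetoxy-3,7,11-trimethyldodeca-6,10-dienal | O=CC[C@H](C)[C@H](OC(C)=O)C/C=C(\C)C[C@@H](OC(C)=O)C=C(C)C | intermediate
13 | {[(1R,2S,4R,5S)-4-acetoxy-2-[(2R,4R)-4-acetoxy-6-methylhept-5-en-2-yl]-5-methylcyclohexyl]oxy}diisopropylsilyl trifluoromethanesulfonate | CC(C)[Si](O[C@@H]1C[C@H](C)[C@H](OC(C)=O)C[C@H]1[C@H](C)C[C@H](C=C(C)C)OC(C)=O)(OS(=O)(=O)C(F)(F)F)C(C)C | intermediate
14 | (1R,2S,4R,5S)-4-acetoxy-2-[(2R,4R)-4-acetoxy-6-methylhept-5-en-2-yl]-5-methylcyclohexan-1-ol | O[C@@H]1C[C@H](C)[C@H](OC(C)=O)C[C@H]1[C@H](C)C[C@H](C=C(C)C)OC(C)=O | intermediate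
15 | angelic acid ((2Z)-2-methylbut-2-enoic acid) | C/C=C(/C)C(=O)O | starting material
16 | (1R,2S,4R,5S)-4-acetoxy-2-[(2R,4R)-4-acetoxy-6-methylhept-5-en-2-yl]-5-methylcyclohexyl (2Z)-2-methylbut-2-enoate (CNP0286954.1) | C/C=C(/C)C(=O)O[C@@H]1C[C@H](C)[C@H](OC(C)=O)C[C@H]1[C@H](C)C[C@H](C=C(C)C)OC(C)=O | target

**Totals**
Total step count: 7. Longest linear sequence: 7 steps (from 3-methylbut-2-enal).

**Three steps most likely to fail**

Step 6 (highest risk). The C7 cation may be captured by the C9 acetate carbonyl (six-membered acetoxonium ion) or lose a proton before the hydride arrives. The silyl triflate may also ionise the allylic acetate, and the C7 selectivity rests on a conformational argument. Fallback: setting out from 12, the ring is closed by a concerted carbonyl-ene reaction promoted by aluminium tris(2,6-diphenylphenoxide) (CH2Cl2, −78 °C). This Lewis acid binds the aldehyde in preference to the esters and transfers a C8 hydrogen, giving (1R,2S,4R,5S)-4-acetoxy-2-[(2E,4S)-4-acetoxy-6-methylhepta-2,5-dien-2-yl]-5-methylcyclohexan-1-ol F1 with the same C1 and C6 configuration. Hydroxyl-directed hydrogenation of F1 with [Ir(cod)(PCy3)(py)]PF6 and H2 (CH2Cl2, 0 °C) then delivers hydrogen to C7 from the face of the C1 hydroxyl (C6–H eclipsing the alkene) and comes back to the route at 14.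

Step 3. The free allylic secondary alcohol may be dehydrogenated or epimerised by the iridium hydride, and the transient β,γ-unsaturated aldehyde may slip into conjugation. Fallback: setting out from 7, only the primary alcohol is oxidised with 2,2,6,6-tetramethylpiperidin-1-oxyl/PhI(OAc)2 (CH2Cl2, 0 °C) to hydroxy aldehyde 9, now isolated crude. Crotylation at the aldehyde level with (E)-crotylboronic acid pinacol ester under (S)-TRIP catalysis (toluene, −30 °C, anti through the closed chair) comes back at 10; no compound outside the list is made (F0).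

Step 5. Aldehyde/methyl ketone selectivity may be incomplete, and divalent palladium may shift the allylic acetate. Fallback: setting out from 11, the vinyl group alone is hydroborated with 9-BBN-H (THF, 0 °C → rt) to give 9-[(3S,4R,6E,9R)-4,9-diacetoxy-3,7,11-trimethyldodeca-6,10-dien-1-yl]-9-borabicyclo[3.3.1]nonane F2. Oxidation in the same flask (NaBO3·4H2O, THF/H2O) gives (3S,4R,6E,9R)-1-hydroxy-3,7,11-trimethyldodeca-6,10-diene-4,9-diyl diacetate F3, and Dess–Martin periodinane (NaHCO3, CH2Cl2, 0 °C) oxidises F3 to come back at 12.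

**Further compounds**
F1 | step 6 | (1R,2S,4R,5S)-4-acetoxy-2-[(2E,4S)-4-acetoxy-6-methylhepta-2,5-dien-2-yl]-5-methylcyclohexan-1-ol | O[C@@H]1C[C@H](C)[C@H](OC(C)=O)C[C@H]1/C(C)=C/[C@H](C=C(C)C)OC(C)=O
F0 | step 3 | none | none
F2 | step 5 | 9-[(3S,4R,6E,9R)-4,9-diacetoxy-3,7,11-trimethyldodeca-6,10-dien-1-yl]-9-borabicyclo[3.3.1]nonane | B1(CC[C@H](C)[C@H](OC(C)=O)C/C=C(\C)C[C@@H](OC(C)=O)C=C(C)C)C2CCCC1CCC2
F3 | step 5 | (3S,4R,6E,9R)-1-hydroxy-3,7,11-trimethyldodeca-6,10-diene-4,9-diyl diacetate | OCC[C@H](C)[C@H](OC(C)=O)C/C=C(\C)C[C@@H](OC(C)=O)C=C(C)C
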